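The earlier runs and the new flask are calculated on assumed constants; noise was put on by code.

Late in the larch run the target has nearly stopped: it gains 0.00160 M between 110 min and 130 min, against a scatter of 0.002 M.

| flask | substrate | partner | catalyst | time |
|---|---|---|---|---|
| larch | 0.400 M | 0.400 M | 0.0400 M |  |
| ash | 0.400 M | 1.20 M | 0.0400 M |  |
| alder | 0.160 M | 0.160 M | 0.0400 M | 130 min |

| run | time / min | [target] / M |
|---|---|---|
| larch run | 19 | 0.0963 |
| larch run | 37 | 0.1434 |
| larch run | 56 | 0.1655 |
| larch run | 74 | 0.1750 |
| larch run | 93 | 0.1897 |
| larch run | 110 | 0.1962 |
| larch run | 130 | 0.1978 |
| ash run | 19 | 0.2142 |
| ash run | 37 | 0.2300 |
| ash run | 56 | 0.2003 |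
| ash run | 74 | 0.1738 |
| ash run | 93 | 0.1520 |
| ash run | 110 | 0.1333 |
| ash run | 130 | 0.1222 |

(each reading ± 0.002 M)

- Overall: substrate + partner -> target, with catalyst as catalyst.
- Constant volume, constant temperature.
- Readings of a species count what is bound in complexes too.
- An order is taken over about fifteen percent of the charge, up and down.

- order of the initial rate in [partner], near the charge of the larch run, the rate being that where two percent of its substrate are target
- target in the alder run at 130 min, as a share of the substrate charged

What is the zero of your scale? The symmetric case. The larch run charges equal substrate and partner, and each target takes one of each, so with no other route and no way back the target ends at the charge, 0.400 M.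

Where does the larch run stand? Its target at the last reading per partner charged is 49.4%; I call this the partner share.

Why carry that to the alder run? Its charges are equal too, and it is asked at 130 min, the time of that last larch reading, so its partner share is the asked share of substrate. Where every route taking partner is pseudo-first-order in partner, with the same constants in both flasks, the partner share at a given time does not change with the partner charge.

Is the target route first order in partner? The first reading of the ash run is 2.22 times that of the larch run for 3.00 times the partner, which gives an order of 0.728. That understates it, since the ash run has already bent: its next gain is 0.0158 M, less than the 0.0471 M of the larch run. I take an order of one.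

And the weak spot? The alder run has 0.400 of the substrate of the larch run, while ash and larch share one substrate charge, so these two runs do not compare two substrate charges. If the target route is slower at less substrate, the alder share can fall below my number, and I cannot say by how much.

Your number, then? 49.4% of the alder substrate, or 0.0790 M of target.

The forecast agrees on the order, 1, but gives 34% for the alder run, 15 percentage points below mine, on the ground that “The catalyst seems to die”.

The alder run gives 47.5%, and the order comes out at 1.0. The steps are:

    catalyst + substrate ⇌ catalyst-substrate complex, settled at all times (8.270 M⁻¹)
    catalyst-substrate complex + partner → target + catalyst + by-product (0.5832 M⁻¹ min⁻¹)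
    partner → lost reagent (0.005370 min⁻¹)
    target + partner → side product (0.02706 M⁻¹ min⁻¹)

Turning partner into lost reagent moves the readings by 14, root mean square, in units of the scatter. The alder share means 0.0761 M of target from 0.160 M of partner, 1.9 points under the larch partner share of 49.4%.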